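**Retrosynthetic overview**
1. The C7 aldehyde and C12 ketone come from a diol by oxidation and the two acids from tert-butyl esters; ring D is closed last by gold-catalysed 5-exo-dig attack of a C12 silyl enol ether on a C8 propargyl group.
2. The ring C enone comes from a β-keto ester: C8 propargylation, C14 carbonyl to alkene via the enol triflate, allylic oxidation at C12; C18 is added by C4 ester-enolate methylation.
3. Key disconnection C9–C10: intermolecular Mukaiyama–Michael addition of a ring A tetrasubstituted silyl enol ether (fragment 1) to methyl 6-oxocyclohex-1-ene-1-carboxylate (fragment 2, ring C).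
4. Fragment 1 (ring A, C5 stereocentre) comes from a Diels–Alder reaction of the ethyl vinyl ketone silyl dienol ether with a menthyloxy butenolide, used as a chiral maleic anhydride equivalent.
5. Ring order: A (Diels–Alder), C (bought as a cyclohexanone, joined at C9–C10), D last.

Assumption: locants follow seco-kaurane numbering (ring A = C1–C5, C10; ring C = C8, C9, C11–C14; ring D = C8, C13–C16; C6, C19 = CO2H; C7 = CHO; C17 = exocyclic CH2; C18, C20 = CH3), and the configuration is taken exactly as written in the given SMILES.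

**Route**

Step 1
Reactants: 1 furfural
Product: 2 5-hydroxyfuran-2(5H)-one (racemic hemiacetal)
Conditions: O2, visible light, 5,10,15,20-tetraphenylporphyrin (cat.), MeOH/CH2Cl2, 0 °C
Reagents that add atoms: dioxygen (O=O)
Why: Singlet-oxygen [4+2] photooxygenation of the furan followed by methanolysis of the endoperoxide expels the formyl carbon as methyl formate and leaves the hydroxybutenolide.

Step 2
Reactants: 2 5-hydroxyfuran-2(5H)-one; 3 (+)-menthol
Product: 4 (5S)-5-[(1S,2R,5S)-menthyloxy]furan-2(5H)-one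
Conditions: p-TsOH (cat.), toluene, reflux with water removal; crystallisation from hexane, mother liquor re-equilibrated with acid
Reagents that add atoms: none
Why: Acid-catalysed acetalisation gives both acetal epimers, and crystallisation with acid-mediated epimerisation funnels the material into the single crystalline (5S) diastereomer.

Step 3
Reactants: 5 pent-1-en-3-one (ethyl vinyl ketone)
Product: 6 (Z)-3-(trimethylsilyloxy)penta-1,3-diene
Conditions: TMSOTf, Et3N, Et2O, 0 °C
Reagents that add atoms: trimethylsilyl triflate (C[Si](C)(C)OS(=O)(=O)C(F)(F)F)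
Why: Soft enolisation and O-silylation of the ethyl ketone gives the (Z)-silyl dienol ether, the geometry that reacts as an s-cis diene.

Step 4
Reactants: 4 (5S)-5-menthyloxyfuranone; 6 (Z)-3-(trimethylsilyloxy)penta-1,3-diene
Product: 8 cis-fused keto acetal-lactone of ring A (C1 ketone; C19 lactone carbonyl on C4; C6 menthyl acetal on C5), via silyl enol ether cycloadduct 7 (not isolated)
Conditions: toluene, 110 °C, sealed tube, 24 h; then 1 M HCl, THF, 0 °C
Reagents that add atoms: none
Why: Endo Diels–Alder addition occurs on the butenolide face anti to the menthyloxy group with the siloxy carbon para to the lactone carbonyl, which sets C5 (S) and a cis C4/C5 ring fusion; mild acid then hydrolyses the enol ether to the C1 ketone.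

Step 5
Reactants: 8 keto acetal-lactone
Product: 9 hydroxy-lactone (lactol, anomer mixture; ring-chain tautomer of the C6 aldehyde / C19 acid)
Conditions: 2 M HCl, 1,4-dioxane, 60 °C
Reagents that add atoms: water (O)
Why: Acid-catalysed acetal hydrolysis releases the menthol auxiliary while the cis-fused lactol keeps C4 and C5 intact.

Step 6
Reactants: 9 lactol
Product: 10 (1R,2S,3R)-3-methyl-4-oxocyclohexane-1,2-dicarboxylic acid (all-cis)
Conditions: NaClO2, NaH2PO4, 2-methylbut-2-ene, t-BuOH/H2O, rt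
Reagents that add atoms: sodium chlorite NaClO2 ([Na+].[O-]Cl=O)
Why: Pinnick oxidation of the ring-opened aldehyde form gives the cis diacid without touching the ketone.

Step 7
Reactants: 10 cis keto diacid
Product: 11 di-tert-butyl (1R,2S,3R)-3-methyl-4-oxocyclohexane-1,2-dicarboxylate
Conditions: 2-methylpropene (excess), H2SO4 (cat.), CH2Cl2, −78 °C to rt, pressure tube
Reagents that add atoms: 2-methylpropene (CC(C)=C)
Why: Acid-catalysed addition of both acids to isobutene (tert-butyl esterification) is insensitive to the steric hindrance at C5.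

Step 8
Reactants: 11 di-tert-butyl keto diester
Product: 12 di-tert-butyl cis-4-(tert-butyldimethylsilyloxy)-3-methylcyclohex-3-ene-1,2-dicarboxylate (C1(OTBS)=C10 enol ether)
Conditions: TBSOTf, Et3N, CH2Cl2, 0 °C to rt; chromatography on Et3N-treated silica
Reagents that add atoms: tert-butyldimethylsilyl triflate (CC(C)(C)[Si](C)(C)OS(=O)(=O)C(F)(F)F)
Why: Equilibrating (thermodynamic) silyl enol ether formation favours the tetrasubstituted C1=C10 isomer, and the minor C1=C2 isomer is removed by chromatography.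

Step 9
Reactants: 13 methyl 2-oxocyclohexane-1-carboxylate
Product: 14 methyl 2-oxo-1-(phenylselanyl)cyclohexane-1-carboxylate (racemic)
Conditions: PhSeCl, pyridine, CH2Cl2, 0 °C
Reagents that add atoms: benzeneselenenyl chloride (Cl[Se]c1ccccc1)
Why: α-Selenenylation of the enolised β-keto ester occurs cleanly at the doubly activated carbon.

Step 10
Reactants: 14 α-phenylselanyl keto ester
Product: 16 methyl 6-oxocyclohex-1-ene-1-carboxylate, via selenoxide 15 (not isolated)
Conditions: 30% H2O2, CH2Cl2, 0 °C to rt; used at once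
Reagents that add atoms: none
Why: Oxidation to the selenoxide and spontaneous syn-elimination give the doubly activated cyclohexenone.

Step 11
Reactants: 12 ring A silyl enol ether; 16 methyl 6-oxocyclohex-1-ene-1-carboxylate
Product: 18 C9–C10 Michael adduct (ring A C1 ketone joined to the ring C methyl 14-oxo-7-oate; C8–H β-keto ester), via C14 silyl enol ether adduct 17 (not isolated)
Conditions: Sc(OTf)3 (20 mol %), CH2Cl2, −78 to −20 °C; then 1 M HCl, THF, 0 °C
Reagents that add atoms: none
Why: In this Mukaiyama–Michael addition the chelated keto ester is attacked by C10 on the face anti to the pseudoaxial C5 ester (sets C10, new bond trans to C6), and an open antiperiplanar transition state with H-9 under ring A and the chelate anti to C1–OSi is expected to set C9.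

Step 12
Reactants: 18 Michael adduct
Product: 19 C1 enol triflate (C1=C2) with the ring C β-keto ester intact
Conditions: KN(SiMe3)2 (2.2 equiv), THF, −78 °C; PhNTf2 (1.05 equiv), −78 to −40 °C; aq. NH4Cl
Reagents that add atoms: N-phenylbis(trifluoromethanesulfonimide) (O=S(=O)(N(c1ccccc1)S(=O)(=O)C(F)(F)F)C(F)(F)F)
Why: Enol triflate formation is chemoselective because, in the dianion, the unstabilised C1/C2 ketone enolate reacts with PhNTf2 at −78 °C while the stabilised β-keto ester enolate does not.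

Step 13
Reactants: 19 C1 enol triflate
Product: 20 ring A 1-ene β-keto ester
Conditions: Pd(OAc)2 (5 mol %), PPh3, HCO2H, Bu3N, DMF, 60 °C
Reagents that add atoms: none
Why: Zerovalent-palladium-catalysed formate reduction of the vinyl triflate replaces C–O by C–H and leaves esters and the β-keto ester untouched.

Step 14
Reactants: 20 ring A 1-ene
Product: 21 ring A saturated β-keto ester (C1 = CH2)
Conditions: H2 (1 atm), Pd/C, EtOAc, rt
Reagents that add atoms: none
Why: Catalytic hydrogenation of the isolated cis-disubstituted alkene completes C1 deoxygenation before any alkyne is present.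

Step 15
Reactants: 21 β-keto ester
Product: 22 C8-(3-trimethylsilylprop-2-ynyl) 14-ketone (C8 quaternary; C15 trans to ring A, C7 ester cis to ring A)
Conditions: NaH, DMF, 0 °C; 3-bromo-1-(trimethylsilyl)prop-1-yne, 0 °C to rt
Reagents that add atoms: 3-bromo-1-(trimethylsilyl)prop-1-yne (C[Si](C)(C)C#CCBr)
Why: β-Keto ester C-alkylation takes place anti to the adjacent pseudoaxial ring A substituent on C9, which sets C8.

Step 16
Reactants: 22 propargylated 14-ketone
Product: 23 C14 enol triflate (C13=C14)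
Conditions: KN(SiMe3)2 (1.1 equiv), THF, −78 °C; PhNTf2, −78 to 0 °C; aq. NH4Cl
Reagents that add atoms: N-phenylbis(trifluoromethanesulfonimide) (O=S(=O)(N(c1ccccc1)S(=O)(=O)C(F)(F)F)C(F)(F)F)
Why: The only ketone can enolise only towards C13 (C8 is quaternary), so enol triflate formation is regiospecific.

Step 17
Reactants: 23 C14 enol triflate
Product: 24 ring C 13-ene (C14–H)
Conditions: Pd(OAc)2 (5 mol %), PPh3, HCO2H, Bu3N, DMF, 60 °C
Reagents that add atoms: none
Why: Palladium-catalysed formate reduction of the vinyl triflate removes the C14 oxygen and leaves the C13=C14 alkene for later oxidation at C12; the silyl-capped alkyne is tolerated.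

Step 18
Reactants: 24 ring C 13-ene
Product: 25 C4-methylated triester (C18 installed; C19 ester cis to C20 and C6)
Conditions: LiN(i-Pr)2 (1.2 equiv), THF, −78 °C; MeI, −78 to −20 °C
Reagents that add atoms: iodomethane (CI)
Why: Ester enolate alkylation occurs at C4 only (C5–H is shielded by two quaternary neighbours), and methyl iodide enters equatorially, anti to the axial C10 methyl, which sets C4 as in podocarpate-type C4 alkylations.

Step 19
Reactants: 25 C4-methylated 13-ene
Product: 26 ring C 13-en-12-one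
Conditions: CrO3, 3,5-dimethylpyrazole, CH2Cl2, −20 °C
Reagents that add atoms: chromium trioxide CrO3 (O=[Cr](=O)=O)
Why: Allylic C–H oxidation by hexavalent chromium can only occur at C12, the sole allylic CH2 of the C13=C14 alkene.

Step 20
Reactants: 26 enone with silyl alkyne
Product: 27 terminal alkyne enone
Conditions: K2CO3, MeOH, rt
Reagents that add atoms: none
Why: Base-catalysed protodesilylation of the alkynylsilane leaves the esters and the hindered enone unchanged.

Step 21
Reactants: 27 terminal alkyne enone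
Product: 29 C12 tert-butyldimethylsilyl enol ether (C12=C13), via lithium enolate 28 (not isolated)
Conditions: LiBH(s-Bu)3, THF, −78 °C; then TBSOTf, −78 to −40 °C
Reagents that add atoms: tert-butyldimethylsilyl triflate (CC(C)(C)[Si](C)(C)OS(=O)(=O)C(F)(F)F)
Why: Conjugate (1,4) hydride reduction of the β-unsubstituted enone gives the C12/C13 enolate regiospecifically, and O-silylation traps it.

Step 22
Reactants: 29 silyl enol ether alkyne
Product: 30 bicyclo[3.2.1]octan-12-one with 16-methylene (7-methyl 6,19-di-tert-butyl triester)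
Conditions: Ph3PAuCl (5 mol %), AgBF4 (5 mol %), CH2Cl2/MeOH (10:1), 40 °C
Reagents that add atoms: none
Why: Cationic monovalent gold activates the alkyne for 5-exo-dig attack by C13 of the enol ether (Conia-ene-type carbocyclisation), and the C13 configuration is fixed by the axial C8 tether.

Step 23
Reactants: 30 bicyclic keto triester
Product: 32 6,19-diacid 7-methyl ester 12-ketone, via bis(trimethylsilyl) ester 31 (not isolated)
Conditions: TMSOTf, 2,6-lutidine, CH2Cl2, 0 °C to rt; then MeOH/H2O
Reagents that add atoms: none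
Why: Silyl triflate-mediated tert-butyl ester cleavage (loss of isobutene) is buffered and non-protic, so the exocyclic alkene does not isomerise, and the methyl ester survives.

Step 24
Reactants: 32 diacid keto ester
Product: 33 7,12-diol 6,19-diacid (C12 epimer from hydride delivery on the bridge face drawn; either epimer serves)
Conditions: LiEt3BH (6 equiv), THF, 0 °C to rt; then 1 M HCl
Reagents that add atoms: none
Why: In this hydride reduction the two acids are protected in situ as lithium carboxylates, so only the hindered methyl ester and the ketone are reduced.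

Step 25
Reactants: 33 diol diacid
Product: 34 target CNP0320711.1
Conditions: Dess–Martin periodinane (3 equiv), CH2Cl2, rt
Reagents that add atoms: none
Why: Dess–Martin oxidation converts the neopentyl primary alcohol into the C7 aldehyde and the C12 alcohol into the ketone without affecting acids or alkene.

**Compound list**
1 | furfural | O=Cc1ccco1 | starting material
2 | 5-hydroxyfuran-2(5H)-one (racemic) | O=C1C=CC(O)O1 | intermediate
3 | (+)-menthol, (1S,2R,5S) | C[C@H]1CC[C@@H]([C@H](C1)O)C(C)C | starting material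
4 | (5S)-5-[(1S,2R,5S)-menthyloxy]furan-2(5H)-one | C[C@H]1CC[C@@H]([C@H](C1)O[C@@H]2C=CC(=O)O2)C(C)C | intermediate
5 | pent-1-en-3-one | CCC(=O)C=C | starting material
6 | (Z)-3-(trimethylsilyloxy)penta-1,3-diene | C/C=C(\O[Si](C)(C)C)C=C | intermediate
7 | endo cycloadduct, C1 trimethylsilyl enol ether (not isolated) | C[C@H]1C(O[Si](C)(C)C)=CC[C@H]2C(=O)O[C@H](O[C@H]3C[C@@H](C)CC[C@@H]3C(C)C)[C@@H]12 | intermediate
8 | cis-fused keto acetal-lactone, (S)-menthyl acetal at C6 | C[C@H]1C(=O)CC[C@H]2C(=O)O[C@H](O[C@H]3C[C@@H](C)CC[C@@H]3C(C)C)[C@@H]12 | intermediate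
9 | hydroxy-lactone (lactol, anomer mixture) | C[C@H]1C(=O)CC[C@H]2C(=O)OC(O)[C@@H]12 | intermediate
10 | (1R,2S,3R)-3-methyl-4-oxocyclohexane-1,2-dicarboxylic acid | C[C@H]1C(=O)CC[C@@H](C(=O)O)[C@H]1C(=O)O | intermediate
11 | di-tert-butyl (1R,2S,3R)-3-methyl-4-oxocyclohexane-1,2-dicarboxylate | C[C@H]1C(=O)CC[C@@H](C(=O)OC(C)(C)C)[C@H]1C(=O)OC(C)(C)C | intermediate
12 | di-tert-butyl cis-4-(tert-butyldimethylsilyloxy)-3-methylcyclohex-3-ene-1,2-dicarboxylate | CC1=C(O[Si](C)(C)C(C)(C)C)CC[C@@H](C(=O)OC(C)(C)C)[C@H]1C(=O)OC(C)(C)C | intermediate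
13 | methyl 2-oxocyclohexane-1-carboxylate | COC(=O)C1CCCCC1=O | starting material
14 | methyl 2-oxo-1-(phenylselanyl)cyclohexane-1-carboxylate | COC(=O)C1([Se]c2ccccc2)CCCCC1=O | intermediate
15 | selenoxide of 14 (not isolated) | COC(=O)C1([Se](=O)c2ccccc2)CCCCC1=O | intermediate
16 | methyl 6-oxocyclohex-1-ene-1-carboxylate | COC(=O)C1=CCCCC1=O | intermediate
17 | Michael adduct as C14 tert-butyldimethylsilyl enol ether (not isolated) | COC(=O)C2=C(O[Si](C)(C)C(C)(C)C)CCC[C@H]2[C@]1(C)C(=O)CC[C@@H](C(=O)OC(C)(C)C)[C@H]1C(=O)OC(C)(C)C | intermediate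
18 | Michael adduct, C1 ketone / ring C β-keto ester (keto form drawn; C8 and C4 epimerisable) | COC(=O)[C@@H]2C(=O)CCC[C@H]2[C@]1(C)C(=O)CC[C@@H](C(=O)OC(C)(C)C)[C@H]1C(=O)OC(C)(C)C | intermediate
19 | C1 enol triflate | COC(=O)[C@@H]2C(=O)CCC[C@H]2[C@]1(C)C(OS(=O)(=O)C(F)(F)F)=CC[C@@H](C(=O)OC(C)(C)C)[C@H]1C(=O)OC(C)(C)C | intermediate
20 | ring A 1-ene β-keto ester | COC(=O)[C@@H]2C(=O)CCC[C@H]2[C@]1(C)C=CC[C@@H](C(=O)OC(C)(C)C)[C@H]1C(=O)OC(C)(C)C | intermediate
21 | ring A saturated β-keto ester | COC(=O)[C@@H]2C(=O)CCC[C@H]2[C@]1(C)CCC[C@@H](C(=O)OC(C)(C)C)[C@H]1C(=O)OC(C)(C)C | intermediate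
22 | C8-(3-trimethylsilylprop-2-ynyl) 14-ketone | C[Si](C)(C)C#CC[C@]2(C(=O)OC)C(=O)CCC[C@H]2[C@]1(C)CCC[C@@H](C(=O)OC(C)(C)C)[C@H]1C(=O)OC(C)(C)C | intermediate
23 | C14 enol triflate | C[Si](C)(C)C#CC[C@]2(C(=O)OC)C(OS(=O)(=O)C(F)(F)F)=CCC[C@H]2[C@]1(C)CCC[C@@H](C(=O)OC(C)(C)C)[C@H]1C(=O)OC(C)(C)C | intermediate
24 | ring C 13-ene | C[Si](C)(C)C#CC[C@]2(C(=O)OC)C=CCC[C@H]2[C@]1(C)CCC[C@@H](C(=O)OC(C)(C)C)[C@H]1C(=O)OC(C)(C)C | intermediate
25 | C4-methylated 13-ene | C[Si](C)(C)C#CC[C@]2(C(=O)OC)C=CCC[C@H]2[C@]1(C)CCC[C@@](C)(C(=O)OC(C)(C)C)[C@H]1C(=O)OC(C)(C)C | intermediate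
26 | ring C 13-en-12-one | C[Si](C)(C)C#CC[C@]2(C(=O)OC)C=CC(=O)C[C@H]2[C@]1(C)CCC[C@@](C)(C(=O)OC(C)(C)C)[C@H]1C(=O)OC(C)(C)C | intermediate
27 | terminal alkyne enone | C#CC[C@]2(C(=O)OC)C=CC(=O)C[C@H]2[C@]1(C)CCC[C@@](C)(C(=O)OC(C)(C)C)[C@H]1C(=O)OC(C)(C)C | intermediate
28 | lithium C12 enolate (not isolated) | C#CC[C@]2(C(=O)OC)CC=C(O[Li])C[C@H]2[C@]1(C)CCC[C@@](C)(C(=O)OC(C)(C)C)[C@H]1C(=O)OC(C)(C)C | intermediate
29 | C12 tert-butyldimethylsilyl enol ether | C#CC[C@]2(C(=O)OC)CC=C(O[Si](C)(C)C(C)(C)C)C[C@H]2[C@]1(C)CCC[C@@](C)(C(=O)OC(C)(C)C)[C@H]1C(=O)OC(C)(C)C | intermediate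
30 | bicyclic 12-ketone, 7-methyl 6,19-di-tert-butyl triester | C=C1C[C@]2(C(=O)OC)C[C@H]1C(=O)C[C@H]2[C@]1(C)CCC[C@@](C)(C(=O)OC(C)(C)C)[C@H]1C(=O)OC(C)(C)C | intermediate
31 | bis(trimethylsilyl) 6,19-ester (not isolated) | C=C1C[C@]2(C(=O)OC)C[C@H]1C(=O)C[C@H]2[C@]1(C)CCC[C@@](C)(C(=O)O[Si](C)(C)C)[C@H]1C(=O)O[Si](C)(C)C | intermediate
32 | 6,19-diacid 7-methyl ester 12-ketone | C=C1C[C@]2(C(=O)OC)C[C@H]1C(=O)C[C@H]2[C@]1(C)CCC[C@@](C)(C(=O)O)[C@H]1C(=O)O | intermediate
33 | 7,12-diol 6,19-diacid | C=C1C[C@]2(CO)C[C@H]1[C@@H](O)C[C@H]2[C@]1(C)CCC[C@@](C)(C(=O)O)[C@H]1C(=O)O | intermediate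
34 | CNP0320711.1 | C=C1C[C@]2(C=O)C[C@H]1C(=O)C[C@H]2[C@]1(C)CCC[C@@](C)(C(=O)O)[C@H]1C(=O)O | target

**Totals and risks**

Total steps: 25. Longest linear sequence: 22 steps (1, 2, 4–8, 11–25).

Risk 1, step 11 (hindered Mukaiyama–Michael; C9 selectivity rests on a transition-state model, not on precedent for this pair). Fallback: replace the silyl enol ether and open transition state by a secondary-enamine (aza-ene type) Michael addition. Ketone 11 is condensed with benzylamine (toluene, 4 Å sieves) to the N-benzyl imine F1. Its more substituted enamine tautomer adds to 16 (neat or THF, 40 °C) through a closed proton-transfer transition state, regiospecifically at C10, to give the imine adduct F2. Aqueous acetic acid (10%) hydrolyses F2 to 18. This sets out from 11 and comes back at 18; step 8 is then not needed.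

Risk 2, step 12 (triflating one enolate of a dianion). Fallback: mask the β-keto ester instead of relying on kinetic selectivity. Compound 18 is O-silylated (TBSCl, imidazole, DMF) back to the enol ether 17, now isolated. Its only enolisable ketone is triflated (KN(SiMe3)2, PhNTf2) to the enol triflate F3, which is reduced (Pd(OAc)2, PPh3, HCO2H, Bu3N) to the cyclohexene F4 and hydrogenated (H2, Pd/C) to the saturated silyl enol ether F5. 1 M HCl in THF then unmasks the β-keto ester. This sets out from 18 and comes back at 21.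

Risk 3, step 19 (allylic oxidation; moderate yields, possible attack at the propargylic CH2). Fallback: bring in the C12 oxygen by 1,3-carbonyl transposition. From ketone 22, IBX (DMSO/fluorobenzene, 70 °C) gives the enone F6, tert-butyl hydroperoxide/DBU the epoxy ketone F7, and hydrazine hydrate/acetic acid (Wharton transposition) the allylic alcohol F8. C4 is then methylated on the alkoxide/ester-enolate dianion (LiN(i-Pr)2 2.2 equiv, MeI) to the C4-methylated allylic alcohol F9, and Dess–Martin oxidation gives 26. This sets out from 22 and comes back at 26, replacing steps 16–19; the C12 configuration in F7–F9 is inconsequential.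

Further compounds
F1 | step 11 | N-benzyl imine of 11 | C[C@H]1C(=NCc2ccccc2)CC[C@@H](C(=O)OC(C)(C)C)[C@H]1C(=O)OC(C)(C)C
F2 | step 11 | N-benzyl imine of Michael adduct 18 | COC(=O)[C@@H]2C(=O)CCC[C@H]2[C@]1(C)C(=NCc3ccccc3)CC[C@@H](C(=O)OC(C)(C)C)[C@H]1C(=O)OC(C)(C)C
F3 | step 12 | C1 enol triflate of silyl enol ether 17 | COC(=O)C2=C(O[Si](C)(C)C(C)(C)C)CCC[C@H]2[C@]1(C)C(OS(=O)(=O)C(F)(F)F)=CC[C@@H](C(=O)OC(C)(C)C)[C@H]1C(=O)OC(C)(C)C
F4 | step 12 | ring A 1-ene C14 silyl enol ether | COC(=O)C2=C(O[Si](C)(C)C(C)(C)C)CCC[C@H]2[C@]1(C)C=CC[C@@H](C(=O)OC(C)(C)C)[C@H]1C(=O)OC(C)(C)C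
F5 | step 12 | ring A saturated C14 silyl enol ether | COC(=O)C2=C(O[Si](C)(C)C(C)(C)C)CCC[C@H]2[C@]1(C)CCC[C@@H](C(=O)OC(C)(C)C)[C@H]1C(=O)OC(C)(C)C
F6 | step 19 | ring C 12-en-14-one | C[Si](C)(C)C#CC[C@]2(C(=O)OC)C(=O)C=CC[C@H]2[C@]1(C)CCC[C@@H](C(=O)OC(C)(C)C)[C@H]1C(=O)OC(C)(C)C
F7 | step 19 | 12,13-epoxy-14-ketone | C[Si](C)(C)C#CC[C@]2(C(=O)OC)C(=O)[C@@H]3O[C@@H]3C[C@H]2[C@]1(C)CCC[C@@H](C(=O)OC(C)(C)C)[C@H]1C(=O)OC(C)(C)C
F8 | step 19 | 13-en-12-ol (Wharton allylic alcohol) | C[Si](C)(C)C#CC[C@]2(C(=O)OC)C=C[C@H](O)C[C@H]2[C@]1(C)CCC[C@@H](C(=O)OC(C)(C)C)[C@H]1C(=O)OC(C)(C)C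
F9 | step 19 | C4-methylated 13-en-12-ol | C[Si](C)(C)C#CC[C@]2(C(=O)OC)C=C[C@H](O)C[C@H]2[C@]1(C)CCC[C@@](C)(C(=O)OC(C)(C)C)[C@H]1C(=O)OC(C)(C)C
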